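The slowness of one hand is what sorts a racemate: the right-handed substrate meets the partner at 3.1 M⁻¹ s⁻¹, the left-handed at 6.4 M⁻¹ s⁻¹.

    partner + left-handed substrate → left-handed product (k1 = 6.4 M⁻¹ s⁻¹, Ea1 = 43.0 kJ mol⁻¹)
    2 partner → self-condensation product (k2 = 2.8 M⁻¹ s⁻¹, Ea2 = 44.0 kJ mol⁻¹)
    partner → decomposed reagent (k3 = 0.013 s⁻¹, Ea3 = 112 kJ mol⁻¹)
    partner + right-handed substrate → right-handed product (k4 = 3.1 M⁻¹ s⁻¹, Ea4 = 40.0 kJ mol⁻¹)
    left-handed substrate ⇌ right-handed substrate (k5 = 0.029 s⁻¹, Ea5 = 110 kJ mol⁻¹)
    (constants at 110 °C)

in all of them: left-handed substrate 28 mM; partner 61.6 mM; right-handed substrate 28 mM; time 6.0 s
- autumn: temperature 110 °C
- summer: temperature 95 °C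
- noon: temperature 125 °C
- midnight: at 125 °C until 1.2 s, from then on at 95 °C

* the flask with the highest share of left-handed product in all that became left-handed product or right-handed product ("all alike" if they lie within 1.5 percentage points) (autumn / summer / noon / midnight / all alike)
* share of left-handed product in all that became left-handed product or right-handed product, autumn
* share of left-handed product in all that became left-handed product or right-handed product, summer
* share of left-handed product in all that became left-handed product or right-handed product, noon
* share of left-handed product in all that became left-handed product or right-handed product, midnight

- partner is single-handed; left-handed substrate and right-handed substrate are mirror images of each other, charged as a racemate, each of them at the stated concentration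
- a step written with two of one species runs at k times the square of its concentration and takes two of it each time
- all constants are for 110 °C and move with temperature by the activation energies
- the handed part of partner does not stay in what it makes, so the products of the two hands are mirror images too

Follow one substrate molecule. Both hands see the same partner at the same moment, so the partner cancels from the odds, and the left-handed substrate goes 2.06 times as fast as the right-handed. This ratio of the two constants is the selectivity factor s. With a and b the fractions of each hand's charge still unreacted, and no interconversion, a equals b to the power s, and the share asked for is what the left hand lost over what both lost. The first product comes out 67.4% left-handed, and the share slides down from there.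

Which numbers must be known well? The value of s comes first. From the coldest flask to the hottest it grows by a factor of 1.08, which lifts the starting share by about 1.6 percentage points, close to the margin of 1.5 points.

The partner's fate sets the clock, the time integral of partner concentration. In autumn, ignoring the substrates gives a clock of 0.200 M·s and a share of 61.0%. Letting both substrates and decomposition draw at their starting rate, 0.279 s⁻¹, throughout gives 0.124 M·s and 63.2%. A clock 1.61 times as long thus costs 2.2 points. Decomposition hardly counts, at 0.013 s⁻¹.

Interconversion has a relaxation half-life of 12.0 s in autumn and 3.25 s at noon, so it refills the fast hand faster at noon than in autumn. My reckoning commits to about 63.2% for autumn and to all alike, with noon the likeliest to stand above.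

The forecast reads all alike, with 63.1%, 63%, 64.2% and 63.8% for autumn, summer, noon and midnight, and “the largest gap is about 1.2 points”.

The simulation gives 63.1%, 63.0%, 64.1% and 63.8% in the same order, so the answer is all alike, with noon over summer by 1.1 points. The noon flask ends with 43% of its left-handed and 54% of its right-handed charge, an apparent ratio of logarithms of 1.37.

In noon's neighbour with 250 mM of partner, 24% of the right-handed charge remains. With s near 2.14 at noon, the rule gives 4.57% of the left-handed charge and a share of 55.7%. The run gives 59.5%, with 14% of the left-handed charge remaining.

The numbers were chosen freely.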